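The numbers in the tables were computed for substances that don't exist, and the scatter is random.

The leftover in larch at 6.00 h was 24% of the free monomer, with 34% in chains, so 42.0% of the charge had gone by another route, which I read as the protic impurity taking monomer one to one.

- larch: free monomer 1.5 M; protic impurity 0.75 M; pre-initiator 2 mol%; the very flask that is asked about, followed so far
- flask: free monomer 1.5 M; protic impurity 0.750 M; pre-initiator 2 mol%; time 15 h

larch run (percent of the free monomer charged)

| time / h | monomer in chains / % | free monomer / % |
|---|---|---|
| 1.00 | 1 | 86 |
| 2.00 | 6 | 67 |
| 3.00 | 14 | 57 |
| 4.00 | 21 | 41 |
| 5.00 | 27 | 35 |
| 6.00 | 34 | 24 |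

(each reading ± 2 percentage points)

* whether the average number of monomer units in a chain (chains begun, living or dead) reaches 30 by 15 h (yes / no)
* average number of monomer units in a chain (chains begun, living or dead) at 15 h

- the average divides the monomer in chains by the number of chains begun, living and dead together
- the earlier runs do not show the number of chains; that part of a forecast is a guess

I turned the settings by hand, one after the other. Time came first: the readings gave a pseudo-first-order loss of free monomer of 0.257 h⁻¹, which by my reckoning left about 2.38% at 15 h. The protic impurity at 0.750 M claimed 50.0% of the free monomer, and the rest could enter chains. The pre-initiator loading of 2 mol% then offered 0.0300 M of possible starts. From these two I took the full-start length, the monomer units per chain if every pre-initiator began one chain and the impurity took its whole claim: 25.0. The started share is the chains begun over the pre-initiator charged, and a length of 30 asked that this share stay under 83.3%.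

Growth of chains per free monomer read 0.0970 h⁻¹ around 2.00 h and 0.186 h⁻¹ around 5.00 h, faster late than early, so I took it that chains were still being started as the monomer ran down. My guess for the started share was about half, which made my own answer yes, with a length near 50.0.

The forecast answered no with a length of 27, remarking: “The chain count is a guess”.

Larch gave yes, with a length of 59.5 at 15 h, and passed 30 at 2.64 h.

    free monomer + initiator → living end + monomer in chains (k = 0.0190 L mol⁻¹ min⁻¹)
    free monomer + living end → monomer in chains + living end, rate k2*[living end]*[free monomer] (k = 0.389 L mol⁻¹ min⁻¹)
    protic impurity + free monomer → quenched substrate (k = 0.00513 L mol⁻¹ min⁻¹)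
    pre-initiator ⇌ initiator (K = 0.490, k = 0.00175 min⁻¹)

At 15.0 h the living end stood at 0.0140 M, a started share of 46.7%, less than the critical 83.3%, while 38.4% of the pre-initiator and 0.00448 M of initiator remained unused. In a run of larch with the quench step taken away, the length at 15 h rose from 59.5 to 91.0. With no impurity claim the full-start length of that run is 50.0, which puts its started share near 54.9%.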